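**Plan**
1. Retrosynthetic cuts: first the four O–benzyl bonds, then the biaryl bond C4 (ring A)–C1' (ring B). Last, in one operation, both ends of the tether are cut, C5 (ring A)–CH2 and CH2–C1'' (ring C).
2. Enabling feature: the C5–CH2–CH2–C1'' bridge is a two-carbon unit with a different arene on each carbon, that is, a vinyl group arylated twice. In a vinylboron ate complex, ring C reaches one carbon by 1,2-shift from boron and ring A reaches the other from palladium.
3. No ring is built, since rings A, B and C are bought as benzenes. Ring A comes from mirror-symmetric methyl 2,6-dihydroxy-4-methoxybenzoate: benzylating one ortho OH and triflating the other fixes C3–O, C5 and C1–OMe, and the ester marks C4.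
4. Forward order: ring A triflate + vinylboronate + ring C aryllithium (step 4); C–B to C–H; CO2Me to CO2H to iodide (ipso-iododecarboxylation); Suzuki–Miyaura union with a ring B boronate; global hydrogenolysis.
5. Stereochemistry: the target has no stereocentre. The boron-bearing carbon created in step 4 is set by the chiral ligand and erased in step 5.

Key step: step 4

Assumption: the target SMILES carries no stereodescriptor and its biaryl axis (ortho groups OH, CH2CH2Ar, OH) is taken as freely rotating, so no axial control is planned; the boronate from the key step is drawn (S) only for definiteness, and its antipode serves equally.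

**Step 1**
Reactants: 1 methyl 2,4,6-trihydroxybenzoate
Product: 2 methyl 2,6-dihydroxy-4-methoxybenzoate
Conditions: MeOH (1.0 equiv), PPh3, DIAD, THF, 0 °C → rt
Reagents that add atoms: methanol, CO
Why: Mitsunobu etherification should pick the most acidic and only non-chelated phenol (para to the ester), because the two ortho hydroxyls are hydrogen-bonded to the ester, and the neutral medium avoids C-methylation of the phloroglucinol nucleus.

**Step 2**
Reactants: 2 methyl 2,6-dihydroxy-4-methoxybenzoate
Product: 3 methyl 2-(benzyloxy)-6-hydroxy-4-methoxybenzoate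
Conditions: BnBr (1.0 equiv), K2CO3, acetone, reflux
Reagents that add atoms: benzyl bromide, BrCc1ccccc1
Why: Williamson etherification of one of two equivalent phenols should stop at the monoether, because the remaining hydroxyl then holds the ester carbonyl in an undivided, stronger hydrogen bond and sits next to a more crowded ester.

**Step 3**
Reactants: 3 methyl 2-(benzyloxy)-6-hydroxy-4-methoxybenzoate
Product: 4 methyl 2-(benzyloxy)-4-methoxy-6-[(trifluoromethanesulfonyl)oxy]benzoate
Conditions: Tf2O, pyridine, CH2Cl2, 0 °C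
Reagents that add atoms: trifluoromethanesulfonic anhydride, O=S(=O)(OS(=O)(=O)C(F)(F)F)C(F)(F)F
Why: O-sulfonylation with triflic anhydride and pyridine is routine even for chelated salicylate-type phenols and touches neither the ester nor the ethers.

**Step 4**
Reactants: 5 1-(benzyloxy)-3-bromobenzene; 6 vinylboronic acid pinacol ester (2-ethenyl-4,4,5,5-tetramethyl-1,3,2-dioxaborolane); 4 methyl 2-(benzyloxy)-4-methoxy-6-[(trifluoromethanesulfonyl)oxy]benzoate
Product: 9 methyl 2-(benzyloxy)-6-{(2S)-2-[3-(benzyloxy)phenyl]-2-(4,4,5,5-tetramethyl-1,3,2-dioxaborolan-2-yl)ethyl}-4-methoxybenzoate, via [3-(benzyloxy)phenyl]lithium 7 (not isolated), via lithium aryl(vinyl)pinacolatoborate 8 (not isolated)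
Conditions: 5, n-BuLi, THF, −78 °C; 6, −78 °C → rt; evaporate (removes n-BuBr); 4, Pd(OAc)2 (3 mol %), MandyPhos [1,1'-bis{bis(4-methoxy-3,5-dimethylphenyl)phosphino}-2,2'-bis{α-(dimethylamino)benzyl}ferrocene, one enantiomer] (3.6 mol %), THF, 60 °C
Reagents that add atoms: none
Why: This is the palladium-catalysed conjunctive cross-coupling, a known three-component reaction of vinylboron ate complexes with aryl triflates. Oxidative addition of the C–OTf bond of 4 to zerovalent palladium gives a cationic arylpalladium that binds the vinyl group of 8; the ring C aryl then migrates from boron to the α-carbon (ring C–CH bond) as palladium takes the β-carbon, and reductive elimination forms CH2–C5 of ring A. No ring is closed. The one new stereocentre, the boron-bearing benzylic carbon, is set by the chiral bisphosphine, which decides the alkene face that palladium occupies during the shift, and its sense is immaterial because step 5 removes it. The selectivity needed is metallate shift over direct aryl or vinyl transmetallation and over β-hydride elimination, and it is secured by the non-coordinating triflate of 4, the halide-free medium (n-BuBr is pumped off and no lithium halide is formed) and the wide-bite-angle ferrocenyl ligand. The ester of 4 is safe because 6 has consumed all of 7 before 4 is added, and a four-coordinate boronate does not add to a di-ortho-substituted benzoate.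

**Step 5**
Reactants: 9 methyl 2-(benzyloxy)-6-{(2S)-2-[3-(benzyloxy)phenyl]-2-(pinacolboryl)ethyl}-4-methoxybenzoate
Product: 10 methyl 2-(benzyloxy)-6-{2-[3-(benzyloxy)phenyl]ethyl}-4-methoxybenzoate
Conditions: Bu4NF·3H2O (3 equiv), toluene, 60 °C
Reagents that add atoms: none
Why: In this fluoride-promoted protodeboronation of a benzylic boronic ester, fluoride forms the four-coordinate boronate and the hydrate water protonates its benzylic C–B bond, which leaves the hindered ester and the benzyl ethers intact and turns the stereocentre into CH2.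

**Step 6**
Reactants: 10 methyl 2-(benzyloxy)-6-{2-[3-(benzyloxy)phenyl]ethyl}-4-methoxybenzoate
Product: 11 2-(benzyloxy)-6-{2-[3-(benzyloxy)phenyl]ethyl}-4-methoxybenzoic acid
Conditions: KOH, DMSO/H2O, 100 °C; then cold 1 M HCl to pH 3
Reagents that add atoms: potassium hydroxide, [K+].[OH-]
Why: Saponification of a di-ortho-substituted benzoate needs poorly solvated hydroxide in hot aqueous DMSO, conditions established for 2-benzyloxy-4-methoxy-6-alkylbenzoates, and cold acidification guards the electron-rich acid against protodecarboxylation.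

**Step 7**
Reactants: 11 2-(benzyloxy)-6-{2-[3-(benzyloxy)phenyl]ethyl}-4-methoxybenzoic acid
Product: 12 1-(benzyloxy)-3-{2-[3-(benzyloxy)phenyl]ethyl}-2-iodo-5-methoxybenzene
Conditions: I2 (3 equiv), K3PO4 (1 equiv), MeCN, 100 °C, sealed tube
Reagents that add atoms: iodine, II
Why: Metal-free ipso-iododecarboxylation (a Hunsdiecker-type halodecarboxylation) is established for electron-rich ortho-alkoxybenzoic acids; here the ipso carbon is activated by the ortho OBn and para OMe groups, and loss of CO2 relieves the strain of the twisted carboxylate.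

**Step 8**
Reactants: 13 2-bromobenzene-1,4-diol
Product: 14 1,4-bis(benzyloxy)-2-bromobenzene
Conditions: BnBr (2.3 equiv), K2CO3, DMF, 60 °C
Reagents that add atoms: benzyl bromide, BrCc1ccccc1
Why: Exhaustive Williamson benzylation of both phenols under nitrogen masks the oxidation-prone hydroquinone with the same group used on rings A and C.

**Step 9**
Reactants: 14 1,4-bis(benzyloxy)-2-bromobenzene
Product: 15 2-[2,5-bis(benzyloxy)phenyl]-4,4,5,5-tetramethyl-1,3,2-dioxaborolane
Conditions: B2pin2, PdCl2(dppf) (3 mol %), KOAc, 1,4-dioxane, 90 °C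
Reagents that add atoms: bis(pinacolato)diboron, CC1(C)OB(OC1(C)C)B1OC(C)(C)C(C)(C)O1
Why: Miyaura borylation of an aryl bromide tolerates ortho alkoxy groups, and the weak base KOAc prevents homocoupling.

**Step 10**
Reactants: 12 1-(benzyloxy)-3-{2-[3-(benzyloxy)phenyl]ethyl}-2-iodo-5-methoxybenzene; 15 2-[2,5-bis(benzyloxy)phenyl]-4,4,5,5-tetramethyl-1,3,2-dioxaborolane
Product: 16 2,2',5'-tris(benzyloxy)-6-{2-[3-(benzyloxy)phenyl]ethyl}-4-methoxy-1,1'-biphenyl
Conditions: Pd(OAc)2 (5 mol %), SPhos (10 mol %), K3PO4, toluene/H2O, 90 °C, 15 in excess (1.5 equiv)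
Reagents that add atoms: none
Why: Suzuki–Miyaura coupling with a bulky dialkylbiarylphosphine is the standard route to tri-ortho-substituted biaryls, and fast transmetallation at this temperature should outrun intramolecular C–H arylation of the benzyl ether or of ring C.

**Step 11**
Reactants: 16 2,2',5'-tris(benzyloxy)-6-{2-[3-(benzyloxy)phenyl]ethyl}-4-methoxy-1,1'-biphenyl
Product: 17 6-[2-(3-hydroxyphenyl)ethyl]-4-methoxy-1,1'-biphenyl-2,2',5'-triol (CNP0121738.0)
Conditions: H2 (1 atm), 10 % Pd/C, EtOAc/MeOH, rt; work-up under argon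
Reagents that add atoms: none
Why: Catalytic hydrogenolysis cleaves all four aryl benzyl ethers in one operation and leaves the aryl methyl ether and the saturated bridge untouched.

**Compound list**
1 | methyl 2,4,6-trihydroxybenzoate | COC(=O)c1c(O)cc(O)cc1O | starting material
2 | methyl 2,6-dihydroxy-4-methoxybenzoate | COC(=O)c1c(O)cc(OC)cc1O | intermediate
3 | methyl 2-(benzyloxy)-6-hydroxy-4-methoxybenzoate | COC(=O)c1c(O)cc(OC)cc1OCc1ccccc1 | intermediate
4 | methyl 2-(benzyloxy)-4-methoxy-6-[(trifluoromethanesulfonyl)oxy]benzoate | COC(=O)c1c(OCc2ccccc2)cc(OC)cc1OS(=O)(=O)C(F)(F)F | intermediate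
5 | 1-(benzyloxy)-3-bromobenzene | Brc1cccc(OCc2ccccc2)c1 | starting material
6 | vinylboronic acid pinacol ester | C=CB1OC(C)(C)C(C)(C)O1 | starting material
7 | [3-(benzyloxy)phenyl]lithium | [Li]c1cccc(OCc2ccccc2)c1 | intermediate
8 | lithium [3-(benzyloxy)phenyl](ethenyl)(pinacolato)borate | [Li+].C=C[B-]1(c2cccc(OCc3ccccc3)c2)OC(C)(C)C(C)(C)O1 | intermediate
9 | methyl 2-(benzyloxy)-6-{(2S)-2-[3-(benzyloxy)phenyl]-2-(4,4,5,5-tetramethyl-1,3,2-dioxaborolan-2-yl)ethyl}-4-methoxybenzoate | COC(=O)c1c(OCc2ccccc2)cc(OC)cc1C[C@H](B1OC(C)(C)C(C)(C)O1)c1cccc(OCc2ccccc2)c1 | intermediate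
10 | methyl 2-(benzyloxy)-6-{2-[3-(benzyloxy)phenyl]ethyl}-4-methoxybenzoate | COC(=O)c1c(OCc2ccccc2)cc(OC)cc1CCc1cccc(OCc2ccccc2)c1 | intermediate
11 | 2-(benzyloxy)-6-{2-[3-(benzyloxy)phenyl]ethyl}-4-methoxybenzoic acid | OC(=O)c1c(OCc2ccccc2)cc(OC)cc1CCc1cccc(OCc2ccccc2)c1 | intermediate
12 | 1-(benzyloxy)-3-{2-[3-(benzyloxy)phenyl]ethyl}-2-iodo-5-methoxybenzene | COc1cc(OCc2ccccc2)c(I)c(CCc2cccc(OCc3ccccc3)c2)c1 | intermediate
13 | 2-bromobenzene-1,4-diol | Oc1ccc(O)c(Br)c1 | starting material
14 | 1,4-bis(benzyloxy)-2-bromobenzene | Brc1cc(OCc2ccccc2)ccc1OCc1ccccc1 | intermediate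
15 | 2-[2,5-bis(benzyloxy)phenyl]-4,4,5,5-tetramethyl-1,3,2-dioxaborolane | CC1(C)OB(OC1(C)C)c1cc(OCc2ccccc2)ccc1OCc1ccccc1 | intermediate
16 | 2,2',5'-tris(benzyloxy)-6-{2-[3-(benzyloxy)phenyl]ethyl}-4-methoxy-1,1'-biphenyl | COc1cc(OCc2ccccc2)c(-c2cc(OCc3ccccc3)ccc2OCc2ccccc2)c(CCc2cccc(OCc3ccccc3)c2)c1 | intermediate
17 | 6-[2-(3-hydroxyphenyl)ethyl]-4-methoxy-1,1'-biphenyl-2,2',5'-triol | COc1cc(O)c(-c2cc(O)ccc2O)c(CCc2cccc(O)c2)c1 | target

**Step count**
Total steps: 11. Longest linear sequence: 9 (steps 1–7, 10, 11, starting from 1).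

**Steps most likely to fail**

Step 4.
- Direct transfer of the aryl or vinyl group from boron to palladium may outrun the metallate shift.
- The ortho ester carbonyl may occupy the free site on the cationic palladium that the alkene needs.
- Traces of halide may shut down the cationic pathway.

The fallback replaces the three-component reaction by a B-alkyl Suzuki–Miyaura coupling. It sets out from 4, 5 and 6 and returns at 10, so step 5 is skipped as well. Suzuki–Miyaura vinylation of 5 with 6 (Pd(PPh3)4, K2CO3, dioxane/H2O, 90 °C) would give 1-(benzyloxy)-3-ethenylbenzene F1. Anti-Markovnikov hydroboration with 9-BBN-H (THF, rt) would give 9-{2-[3-(benzyloxy)phenyl]ethyl}-9-borabicyclo[3.3.1]nonane F2. This borane is coupled in the same flask with 4 (PdCl2(dppf), K3PO4, THF/H2O, 65 °C) to give 10.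

Step 7.
- Iodination of the doubly activated C–H positions of ring A may accompany or replace ipso substitution.
- Plain protodecarboxylation may consume the acid.

The fallback forms the biaryl bond directly from the carboxylate with no halide on ring A. It sets out from 11 and 14 and returns at 16, so step 10 is skipped. A copper-catalysed aromatic Finkelstein exchange on 14 (CuI, NaI, N,N'-dimethylethylenediamine, dioxane, 110 °C) would give 1,4-bis(benzyloxy)-2-iodobenzene F3. The known palladium/silver decarboxylative biaryl coupling of 2,6-disubstituted electron-rich benzoic acids with aryl iodides (PdCl2, AsPh3, Ag2CO3, DMSO, 150 °C) would then join 11 and F3 to give 16.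

Step 5.
- Protonolysis of a secondary benzylic C–B bond may be slow.
- Air oxidation of the boronate may intervene.
- The developing benzylic anion may be acylated by the neighbouring ester.

The fallback removes boron by oxidation, elimination and reduction. It sets out from 9 and returns at 11, so step 6 is skipped.
- Oxidation with retention (NaBO3·4H2O, THF/H2O, rt) would give methyl 2-(benzyloxy)-6-{(2S)-2-[3-(benzyloxy)phenyl]-2-hydroxyethyl}-4-methoxybenzoate F4.
- F4 closes onto the adjacent ester (cat. TsOH, toluene, 60 °C) to give (3S)-8-(benzyloxy)-3-[3-(benzyloxy)phenyl]-6-methoxy-3,4-dihydro-1H-isochromen-1-one F5.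
- Base-induced eliminative ring opening through the toluate-type C4 anion (KOt-Bu, THF, rt, then cold acid) would give 2-(benzyloxy)-6-{(E)-2-[3-(benzyloxy)phenyl]ethenyl}-4-methoxybenzoic acid F6.
- Diimide reduction of F6 (TsNHNH2, NaOAc, DME/H2O, reflux) saturates the stilbene without touching the benzyl ethers and delivers 11.

**Further compounds**
F1 | step 4 | 1-(benzyloxy)-3-ethenylbenzene | C=Cc1cccc(OCc2ccccc2)c1
F2 | step 4 | 9-{2-[3-(benzyloxy)phenyl]ethyl}-9-borabicyclo[3.3.1]nonane | C(Cc1cccc(OCc2ccccc2)c1)B1C2CCCC1CCC2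
F3 | step 7 | 1,4-bis(benzyloxy)-2-iodobenzene | Ic1cc(OCc2ccccc2)ccc1OCc1ccccc1
F4 | step 5 | methyl 2-(benzyloxy)-6-{(2S)-2-[3-(benzyloxy)phenyl]-2-hydroxyethyl}-4-methoxybenzoate | COC(=O)c1c(OCc2ccccc2)cc(OC)cc1C[C@H](O)c1cccc(OCc2ccccc2)c1
F5 | step 5 | (3S)-8-(benzyloxy)-3-[3-(benzyloxy)phenyl]-6-methoxy-3,4-dihydro-1H-isochromen-1-one | O=C1O[C@H](c2cccc(OCc3ccccc3)c2)Cc2cc(OC)cc(OCc3ccccc3)c12
F6 | step 5 | 2-(benzyloxy)-6-{(E)-2-[3-(benzyloxy)phenyl]ethenyl}-4-methoxybenzoic acid | COc1cc(OCc2ccccc2)c(C(=O)O)c(/C=C/c2cccc(OCc3ccccc3)c2)c1
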